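A ratio opens my books: Friday's flask carries 1.55 times the catalyst of Saturday's flask, and I want to know what that ratio does to the clock. Saturday's flask is the one asked about, followed further.

common to all: left-handed substrate 0.10 M; right-handed substrate 0.10 M; added ligand 3.4 mM

| flask | partner | catalyst | remark | time |
|---|---|---|---|---|
| Saturday's | 3 equiv | 1.1 mol% | the very flask that is asked about, followed so far |  |
| Friday's | 3 equiv | 1.7 mol% | run made earlier |  |
| flask | 3.00 equiv | 1.1 mol% |  | 4.0 d |

Saturday's run (percent of the left-handed substrate and right-handed substrate together charged)

| time / h | left-handed substrate / % | right-handed substrate / % |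
|---|---|---|
| 6.00 | 38.8 | 49.2 |
| 15.0 | 32.2 | 49.4 |
| 30.0 | 27.7 | 50.3 |
| 50.0 | 21.2 | 48.8 |

Friday's run (percent of the left-handed substrate and right-handed substrate together charged)

| time / d | left-handed substrate / % | right-handed substrate / % |
|---|---|---|
| 0.208 | 33.5 | 49.5 |
| 0.500 | 26.8 | 49.0 |
| 1.25 | 18.8 | 51.3 |
| 3.00 | 10.4 | 51.2 |

(scatter of a reading: 1 percentage point)

- part of the left-handed substrate and right-handed substrate charged together that has reacted at 4.0 d
- excess of left-handed product over right-handed product in the product at 4.0 d
- excess of right-handed substrate over left-handed substrate among what is left of the two at 4.0 d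

My ledger follows the left-handed substrate, the limiting reagent against 3.00 equiv of partner. I count in percent of both substrates charged, so this account opens at 50.0 %.

The first entry is the right-handed substrate. Its readings wander between 48.8 % and 51.3 % with a scatter of 1 percentage point, so I book no loss for it. The second entry is product: at 50.0 h, Saturday's flask reads a loss of 28.8 % of left-handed substrate, and I book that as left-handed product.

The third entry is time. Saturday's flask reads 27.7 % at 30.0 h and Friday's flask reads 26.8 % at 0.500 d. These differ by 0.9 points against that scatter, so I treat them as one level of left-handed substrate, which Friday's flask reads sooner by a factor of 2.50. Dividing the logarithm of this factor by the logarithm of the loading ratio gives 2.10, my clock exponent: the powers of ten gained in speed per power of ten of catalyst, as read from these readings.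

To close the books, I set Saturday's flask at 4.0 d beside Friday's flask at 1.60 d. That time falls between Friday's readings of 18.8 % and 10.4 %, and a straight line between them gives my estimate of 17.1 % of left-handed substrate. So I reckon 32.9 % reacted and an excess of right-handed substrate of 49.0 %. With no right-handed product booked, the product excess stands close to 100 percent.

The forecast gives 34.5 %, 99 % and 52.7 %, on the ground that "The rate falls as product builds up, which looks like strong product inhibition". My two substrate figures are lower than its figures.

The flask gives 33.7 % reacted, a product excess of 97.8 % and a substrate excess of 49.7 %.

    partner + catalyst + right-handed substrate → catalyst + right-handed product (k = 3.30 × 10⁻⁴ /M²/s)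
    partner + catalyst + left-handed substrate → catalyst + left-handed product (k = 0.0490 /M²/s)
    partner ⇌ dormant form (K = 2.20, k = 1.00 × 10⁻⁵ /s)
    partner → decomposition product (k = 8.10 × 10⁻⁹ /s)
    catalyst + added ligand ⇌ idle complex (K = 470 /M, k = 0.00550 /M/s)

At 4.00 d, the flask keeps 24 % of its charged partner unbound, less than its 99.3 % of right-handed substrate, with dormant form at 0.162 M. Now the clock exponent goes to a neighbour flask with 0.66 mol% of catalyst. By the exponent its time should stretch by 2.93, so my estimate sets its 4.0 d beside Saturday's flask at 32.8 h, a time that falls between Saturday's readings of 27.7 % and 21.2 %. That neighbour flask ends with 25.4 % of left-handed substrate.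

All runs were computed for an exercise; the scatter is artificial.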